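## Retrosynthetic overview

1. Target 20 comes from its bis-MOM ether 19. Compound 19 comes from the racemic C3 allyl ester 18 by palladium-catalysed decarboxylative asymmetric protonation, which removes the ester and sets C3 as (R).
2. Ring C of 18 is closed in one operation from the open-chain 2-fluoroaryl β-keto allyl ester 16 and formaldehyde. An aldol at C3 makes C2–C3, and the new alkoxide then displaces fluoride at C8a of ring A and makes O1–C8a.
3. Enabling feature: the C4 ketone is α to C3 and, through C4a, ortho to C8a of ring A. One carbonyl therefore acidifies C3–H and activates a C8a–F bond, O1–C2 is a formaldehyde unit, and the 5- and 7-oxygens sit meta to C8a. The C3 allyl ester and the fluorine are temporary groups that the route removes.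
4. Compound 16 comes from aldol addition and oxidation of allyl arylacetate 9 (ring B with its pyran ring) and fluoro aldehyde 13 (ring A).
5. Order of ring formation: the pyran ring on ring B first (step 1, oxa-6π closure), then pyranone ring C (step 11). Rings A and B are bought as arenes.

Key step: step 11

Assumption: with Meldrum's acid as proton donor, the (S)-configured PHOX ligand is taken to deliver the (3R) ketone, by analogy with this catalyst system on 3-aryl-chroman-4-one allyl esters. The sense would be confirmed on the first run and the antipodal ligand used if the opposite is found.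

## Route

Step 1
Reactants: 1 2,4-dihydroxybenzaldehyde; 2 3-methyl-2-butenal
Product: 4 5-hydroxy-2,2-dimethyl-2H-chromene-6-carbaldehyde, via ortho-quinone methide 3 (not isolated)
Conditions: pyridine, 120 °C (sealed vessel)
Reagents that add atoms: none
Why: Chromenylation of a resorcinol (condensation at C3 with the enal, dehydration to the ortho-quinone methide, oxa-6π electrocyclisation); the 2-hydroxyl is held in a hydrogen bond to the formyl group, so the pyran should close on the 4-oxygen and give the angular 5-hydroxy chromene.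

Step 2
Reactants: 4 5-hydroxy-2,2-dimethyl-2H-chromene-6-carbaldehyde
Product: 5 5-methoxy-2,2-dimethyl-2H-chromene-6-carbaldehyde
Conditions: MeI, K2CO3, DMF, 40 °C
Reagents that add atoms: iodomethane, CI
Why: Williamson O-methylation; K2CO3 in DMF is basic enough to open the chelate of the ortho-formyl phenol.

Step 3
Reactants: 5 5-methoxy-2,2-dimethyl-2H-chromene-6-carbaldehyde
Product: 6 5-methoxy-6-(2-methoxyethenyl)-2,2-dimethyl-2H-chromene (E/Z mixture)
Conditions: MeOCH2PPh3Cl, KOtBu, THF, 0 °C → rt
Reagents that add atoms: (methoxymethyl)triphenylphosphonium chloride, COC[P+](c1ccccc1)(c1ccccc1)c1ccccc1.[Cl-]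
Why: Wittig methoxymethylenation as a one-carbon homologation; the alkene geometry is irrelevant because both isomers hydrolyse to the same aldehyde.

Step 4
Reactants: 6 5-methoxy-6-(2-methoxyethenyl)-2,2-dimethyl-2H-chromene
Product: 7 (5-methoxy-2,2-dimethyl-2H-chromen-6-yl)acetaldehyde
Conditions: 2 M aq. HCl, THF, 40 °C; used crude
Reagents that add atoms: water, O
Why: Acid hydrolysis of the enol ether (C-protonation, hemiacetal collapse); the 2,2-dimethylchromene should tolerate dilute aqueous acid, and the sensitive arylacetaldehyde is taken on directly.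

Step 5
Reactants: 7 (5-methoxy-2,2-dimethyl-2H-chromen-6-yl)acetaldehyde
Product: 8 (5-methoxy-2,2-dimethyl-2H-chromen-6-yl)acetic acid
Conditions: NaClO2, NaH2PO4, 2-methyl-2-butene, t-BuOH/H2O, 0 °C → rt
Reagents that add atoms: sodium chlorite, [Na+].[O-]Cl=O
Why: Pinnick oxidation; the alkene scavenger removes HOCl so that neither the chromene double bond nor the electron-rich ring is chlorinated.

Step 6
Reactants: 8 (5-methoxy-2,2-dimethyl-2H-chromen-6-yl)acetic acid
Product: 9 allyl (5-methoxy-2,2-dimethyl-2H-chromen-6-yl)acetate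
Conditions: allyl bromide, K2CO3, DMF, rt
Reagents that add atoms: allyl bromide, C=CCBr
Why: SN2 O-alkylation of the carboxylate.

Step 7
Reactants: 10 5-fluororesorcinol (5-fluorobenzene-1,3-diol)
Product: 12 2-fluoro-4,6-dihydroxybenzaldehyde, via iminium chloride 11 (not isolated)
Conditions: POCl3, DMF, MeCN, 0 °C → rt; then H2O, 50 °C
Reagents that add atoms: N,N-dimethylformamide, CN(C)C=O; water, O
Why: Vilsmeier–Haack formylation; as for resorcinol itself, attack should occur para to one hydroxyl and ortho to the other (two equivalent positions, both ortho to fluorine) and not at the hindered carbon between the hydroxyls.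

Step 8
Reactants: 12 2-fluoro-4,6-dihydroxybenzaldehyde
Product: 13 2-fluoro-4,6-bis(methoxymethoxy)benzaldehyde
Conditions: NaH, MOMCl, DMF, 0 °C → rt
Reagents that add atoms: chloromethyl methyl ether, COCCl
Why: Williamson-type alkylation of both phenoxides; NaH ensures that the chelated ortho-hydroxyl is protected as well.

Step 9
Reactants: 9 allyl (5-methoxy-2,2-dimethyl-2H-chromen-6-yl)acetate; 13 2-fluoro-4,6-bis(methoxymethoxy)benzaldehyde
Product: 15 allyl 3-[2-fluoro-4,6-bis(methoxymethoxy)phenyl]-3-hydroxy-2-(5-methoxy-2,2-dimethyl-2H-chromen-6-yl)propanoate (racemic mixture of diastereomers), via lithium enolate 14 (not isolated)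
Conditions: LiN(i-Pr)2, THF, −78 °C; then 13, −78 °C; AcOH quench at −78 °C
Reagents that add atoms: none
Why: Aldol addition of an ester lithium enolate to a non-enolisable aldehyde; the cold quench should prevent retro-aldol, and both new stereocentres are erased in steps 10 to 12.

Step 10
Reactants: 15 allyl 3-[2-fluoro-4,6-bis(methoxymethoxy)phenyl]-3-hydroxy-2-(5-methoxy-2,2-dimethyl-2H-chromen-6-yl)propanoate
Product: 16 allyl 3-[2-fluoro-4,6-bis(methoxymethoxy)phenyl]-2-(5-methoxy-2,2-dimethyl-2H-chromen-6-yl)-3-oxopropanoate (racemic; keto/enol mixture)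
Conditions: Dess–Martin periodinane, CH2Cl2, 0 °C → rt
Reagents that add atoms: none
Why: Dess–Martin oxidation of the secondary benzylic alcohol to the β-keto ester under near-neutral conditions that should spare the MOM ethers, the allyl ester and the chromene.

Step 11
Reactants: 16 allyl 3-[2-fluoro-4,6-bis(methoxymethoxy)phenyl]-2-(5-methoxy-2,2-dimethyl-2H-chromen-6-yl)-3-oxopropanoate
Product: 18 allyl 3-(5-methoxy-2,2-dimethyl-2H-chromen-6-yl)-5,7-bis(methoxymethoxy)-4-oxochromane-3-carboxylate (racemic), via hydroxymethyl adduct 17 (not isolated)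
Conditions: (CH2O)n (5 equiv), Cs2CO3 (2 equiv), dry DMF, rt 2 h, then 60 °C
Reagents that add atoms: paraformaldehyde (reacts as formaldehyde), C=O
Why: Proposed new method: Cs2CO3 generates the stabilised enolate of 16, which adds through carbon to formaldehyde (aldol hydroxymethylation; C2–C3 bond and quaternary C3), and the primary alkoxide of 17 then adds to the fluorine-bearing ring carbon ortho to the ketone and expels fluoride (intramolecular SNAr through a Meisenheimer enolate; O1–C8a bond), the closest known reaction types being the carbonate-mediated hydroxymethylation of β-keto esters, the formaldehyde annulation of 2-hydroxydeoxybenzoins to isoflavanones and the oxa-SNAr closure of γ-hydroxy 2-fluoroaryl ketones to chroman-4-ones. Ring C, the only ring formed, closes by a 6-endo-trig addition to the C8a=C4a–C4=O vinylogous acceptor followed by elimination, so that the overall event is a formal [4+2] union of formaldehyde with the aryl ketone enolate. C3 arises as a racemic quaternary centre that needs no control, because step 12 replaces the ester by hydrogen under catalyst control. The step needs carbon hydroxymethylation and alkoxide closure to outrun attack of the enolate ester oxygen on C–F (which would give a 2-allyloxychromone) and retro-Claisen cleavage; this should be secured by excess formaldehyde, which holds the substrate as the neutral adduct 17 and keeps the enolate concentration low, by the far higher nucleophilicity of the alkoxide, by a dry non-nucleophilic base at moderate temperature, and by the single ortho-fluorine, which makes the site of closure unambiguous. The two MOM-oxy groups are meta to the C–F carbon and so do not deactivate it by resonance, and the ester, by removing the second α-hydrogen, blocks bis-hydroxymethylation, enone formation and retro-oxa-Michael opening of the product.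

Step 12
Reactants: 18 allyl 3-(5-methoxy-2,2-dimethyl-2H-chromen-6-yl)-5,7-bis(methoxymethoxy)-4-oxochromane-3-carboxylate
Product: 19 (3R)-3-(5-methoxy-2,2-dimethyl-2H-chromen-6-yl)-5,7-bis(methoxymethoxy)chroman-4-one
Conditions: Pd2(dba)3 (5 mol %), (S)-(CF3)3-t-BuPHOX (12.5 mol %), Meldrum's acid (2.5 equiv), 1,4-dioxane, 40 °C
Reagents that add atoms: none
Why: Palladium-catalysed decarboxylative asymmetric protonation of an α-aryl β-keto allyl ester, in which zerovalent palladium ionises the allyl ester, CO2 is lost and the PHOX-bound palladium enolate is protonated at C3 on one face by Meldrum's acid (which also takes up the allyl group), so that C3 is set as (R) under catalyst control in a substrate class (3-aryl-chroman-4-one-3-carboxylates bearing an ortho-substituted aryl group) for which this reaction type is established.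

Step 13
Reactants: 19 (3R)-3-(5-methoxy-2,2-dimethyl-2H-chromen-6-yl)-5,7-bis(methoxymethoxy)chroman-4-one
Product: 20 (3R)-5,7-dihydroxy-3-(5-methoxy-2,2-dimethyl-2H-chromen-6-yl)chroman-4-one
Conditions: ZnBr2 (2.2 equiv), n-PrSH (4.5 equiv), CH2Cl2, 0 °C, 10–15 min; pH 7 buffer work-up
Reagents that add atoms: none
Why: Lewis-acid-assisted transfer of the methoxymethyl groups to the thiol (MOM ether cleavage) is fast, aprotic and cold, so the C3–H stereocentre (no base present, only minutes available for enolisation), the chromene and the aryl methyl ether should remain untouched.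

## Compound list

1 | 2,4-dihydroxybenzaldehyde | O=Cc1ccc(O)cc1O | starting material
2 | 3-methyl-2-butenal | CC(C)=CC=O | starting material
3 | 2-hydroxy-3-(3-methylbut-2-en-1-ylidene)-4-oxocyclohexa-1,5-diene-1-carbaldehyde (ortho-quinone methide, not isolated) | O=CC1=C(O)C(=CC=C(C)C)C(=O)C=C1 | intermediate
4 | 5-hydroxy-2,2-dimethyl-2H-chromene-6-carbaldehyde | O=Cc1ccc2c(c1O)C=CC(C)(C)O2 | intermediate
5 | 5-methoxy-2,2-dimethyl-2H-chromene-6-carbaldehyde | COc1c(C=O)ccc2c1C=CC(C)(C)O2 | intermediate
6 | 5-methoxy-6-(2-methoxyethenyl)-2,2-dimethyl-2H-chromene (E/Z mixture) | COC=Cc1ccc2c(c1OC)C=CC(C)(C)O2 | intermediate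
7 | (5-methoxy-2,2-dimethyl-2H-chromen-6-yl)acetaldehyde | O=CCc1ccc2c(c1OC)C=CC(C)(C)O2 | intermediate
8 | (5-methoxy-2,2-dimethyl-2H-chromen-6-yl)acetic acid | OC(=O)Cc1ccc2c(c1OC)C=CC(C)(C)O2 | intermediate
9 | allyl (5-methoxy-2,2-dimethyl-2H-chromen-6-yl)acetate | C=CCOC(=O)Cc1ccc2c(c1OC)C=CC(C)(C)O2 | intermediate
10 | 5-fluororesorcinol (5-fluorobenzene-1,3-diol) | Oc1cc(O)cc(F)c1 | starting material
11 | [(2-fluoro-4,6-dihydroxyphenyl)methylidene]dimethylammonium chloride (not isolated) | C[N+](C)=Cc1c(O)cc(O)cc1F.[Cl-] | intermediate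
12 | 2-fluoro-4,6-dihydroxybenzaldehyde | O=Cc1c(O)cc(O)cc1F | intermediate
13 | 2-fluoro-4,6-bis(methoxymethoxy)benzaldehyde | COCOc1cc(F)c(C=O)c(OCOC)c1 | intermediate
14 | lithium enolate of 9 (not isolated) | [Li+].C=CCOC([O-])=Cc1ccc2c(c1OC)C=CC(C)(C)O2 | intermediate
15 | allyl 3-[2-fluoro-4,6-bis(methoxymethoxy)phenyl]-3-hydroxy-2-(5-methoxy-2,2-dimethyl-2H-chromen-6-yl)propanoate (racemic, diastereomer mixture) | C=CCOC(=O)C(c1ccc2c(c1OC)C=CC(C)(C)O2)C(O)c1c(F)cc(OCOC)cc1OCOC | intermediate
16 | allyl 3-[2-fluoro-4,6-bis(methoxymethoxy)phenyl]-2-(5-methoxy-2,2-dimethyl-2H-chromen-6-yl)-3-oxopropanoate (racemic) | C=CCOC(=O)C(c1ccc2c(c1OC)C=CC(C)(C)O2)C(=O)c1c(F)cc(OCOC)cc1OCOC | intermediate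
17 | allyl 3-[2-fluoro-4,6-bis(methoxymethoxy)phenyl]-2-(hydroxymethyl)-2-(5-methoxy-2,2-dimethyl-2H-chromen-6-yl)-3-oxopropanoate (racemic, not isolated) | C=CCOC(=O)C(CO)(c1ccc2c(c1OC)C=CC(C)(C)O2)C(=O)c1c(F)cc(OCOC)cc1OCOC | intermediate
18 | allyl 3-(5-methoxy-2,2-dimethyl-2H-chromen-6-yl)-5,7-bis(methoxymethoxy)-4-oxochromane-3-carboxylate (racemic) | C=CCOC(=O)C1(c2ccc3c(c2OC)C=CC(C)(C)O3)COc2cc(OCOC)cc(OCOC)c2C1=O | intermediate
19 | (3R)-3-(5-methoxy-2,2-dimethyl-2H-chromen-6-yl)-5,7-bis(methoxymethoxy)chroman-4-one | COc1c([C@@H]2COc3cc(OCOC)cc(OCOC)c3C2=O)ccc2c1C=CC(C)(C)O2 | intermediate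
20 | (3R)-5,7-dihydroxy-3-(5-methoxy-2,2-dimethyl-2H-chromen-6-yl)chroman-4-one | COc1c([C@@H]2COc3cc(O)cc(O)c3C2=O)ccc2c1C=CC(C)(C)O2 | target

## Step count and risks

Total step count: 13. Longest linear sequence: 11 steps (steps 1–6 and 9–13); steps 7–8 form the second branch.

Steps most likely to fail:

1. Step 11 (proposed new method). What may go wrong: the enolate ester oxygen may attack the fluorinated carbon, or the hydroxymethyl adduct may revert while fluoride displacement on the electron-rich ring stays slow. Fallback with known reaction types, setting out from 9 and returning at 18: methylenation of 9 with paraformaldehyde, K2CO3 and Bu4NI would give allyl 2-(5-methoxy-2,2-dimethyl-2H-chromen-6-yl)prop-2-enoate F1. Commercial 2,4,6-trihydroxybenzaldehyde would be protected twice (MOMCl, i-Pr2NEt; the chelated hydroxyl stays free) to give 2-hydroxy-4,6-bis(methoxymethoxy)benzaldehyde F2. A base-mediated oxa-Michael/aldol annulation of F1 and F2 (Cs2CO3, MeCN) would close ring C through O1–C2 and C3–C4 instead and give allyl 4-hydroxy-3-(5-methoxy-2,2-dimethyl-2H-chromen-6-yl)-5,7-bis(methoxymethoxy)chromane-3-carboxylate F3. Dess–Martin oxidation of F3 would give 18.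

2. Step 12. What may go wrong: insufficient or reversed facial selectivity in the protonation of the palladium enolate, which here is flanked by the 5-MOM-oxy group. Fallback setting out from 18 and returning at 19: non-asymmetric decarboxylation (Pd(OAc)2, PPh3, HCO2H, Et3N, THF) would give racemic 3-(5-methoxy-2,2-dimethyl-2H-chromen-6-yl)-5,7-bis(methoxymethoxy)chroman-4-one F4. Asymmetric transfer hydrogenation with dynamic kinetic resolution (RuCl[(R,R)-TsDPEN](p-cymene), HCO2H/Et3N, 40 °C) should give cis-(3R,4R)-3-(5-methoxy-2,2-dimethyl-2H-chromen-6-yl)-5,7-bis(methoxymethoxy)chroman-4-ol F5. Dess–Martin oxidation (NaHCO3, CH2Cl2, 0 °C) would return the ketone 19 without touching C3.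

3. Step 13. What may go wrong: Lewis-acid-promoted enolisation at C3 (loss of enantiopurity) or ionisation of the allylic aryl ether of the chromene during MOM cleavage. Fallback setting out from 18 and returning at 20, in which the acid step is moved in front of the stereocentre: 3 M aq. HCl in THF at 40 °C would give allyl 5,7-dihydroxy-3-(5-methoxy-2,2-dimethyl-2H-chromen-6-yl)-4-oxochromane-3-carboxylate F6. Silylation (TBSOTf, 2,6-lutidine, CH2Cl2, 0 °C) would give allyl 5,7-bis(tert-butyldimethylsilyloxy)-3-(5-methoxy-2,2-dimethyl-2H-chromen-6-yl)-4-oxochromane-3-carboxylate F7. Decarboxylative asymmetric protonation under the conditions of step 12 would give (3R)-5,7-bis(tert-butyldimethylsilyloxy)-3-(5-methoxy-2,2-dimethyl-2H-chromen-6-yl)chroman-4-one F8. Buffered desilylation (HF·pyridine, THF/pyridine, 0 °C) would give 20.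

Further compounds

F1 | step 11 | allyl 2-(5-methoxy-2,2-dimethyl-2H-chromen-6-yl)prop-2-enoate | C=CCOC(=O)C(=C)c1ccc2c(c1OC)C=CC(C)(C)O2
F2 | step 11 | 2-hydroxy-4,6-bis(methoxymethoxy)benzaldehyde | COCOc1cc(O)c(C=O)c(OCOC)c1
F3 | step 11 | allyl 4-hydroxy-3-(5-methoxy-2,2-dimethyl-2H-chromen-6-yl)-5,7-bis(methoxymethoxy)chromane-3-carboxylate (racemic, diastereomer mixture) | C=CCOC(=O)C1(c2ccc3c(c2OC)C=CC(C)(C)O3)COc2cc(OCOC)cc(OCOC)c2C1O
F4 | step 12 | racemic 3-(5-methoxy-2,2-dimethyl-2H-chromen-6-yl)-5,7-bis(methoxymethoxy)chroman-4-one | COc1c(C2COc3cc(OCOC)cc(OCOC)c3C2=O)ccc2c1C=CC(C)(C)O2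
F5 | step 12 | (3R,4R)-3-(5-methoxy-2,2-dimethyl-2H-chromen-6-yl)-5,7-bis(methoxymethoxy)chroman-4-ol (cis) | COc1c([C@@H]2COc3cc(OCOC)cc(OCOC)c3[C@@H]2O)ccc2c1C=CC(C)(C)O2
F6 | step 13 | allyl 5,7-dihydroxy-3-(5-methoxy-2,2-dimethyl-2H-chromen-6-yl)-4-oxochromane-3-carboxylate (racemic) | C=CCOC(=O)C1(c2ccc3c(c2OC)C=CC(C)(C)O3)COc2cc(O)cc(O)c2C1=O
F7 | step 13 | allyl 5,7-bis(tert-butyldimethylsilyloxy)-3-(5-methoxy-2,2-dimethyl-2H-chromen-6-yl)-4-oxochromane-3-carboxylate (racemic) | C=CCOC(=O)C1(c2ccc3c(c2OC)C=CC(C)(C)O3)COc2cc(O[Si](C)(C)C(C)(C)C)cc(O[Si](C)(C)C(C)(C)C)c2C1=O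
F8 | step 13 | (3R)-5,7-bis(tert-butyldimethylsilyloxy)-3-(5-methoxy-2,2-dimethyl-2H-chromen-6-yl)chroman-4-one | COc1c([C@@H]2COc3cc(O[Si](C)(C)C(C)(C)C)cc(O[Si](C)(C)C(C)(C)C)c3C2=O)ccc2c1C=CC(C)(C)O2
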